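**Retrosynthetic overview**
- Target 11 comes from dehydrogenative aromatisation of 2,3-dibromo-6-aryloxycyclohex-2-enone 10, so the phenol ring is built de novo with the C–Br, C–OH and C–OAr positions fixed by the ring construction.
- 10 comes from 2-bromo-1,3-dione 9 (vinylogous acid to vinyl bromide), and 9 from 4-aryloxycyclohexane-1,3-dione 8 by C2 bromination.
- 8 comes from keto ester 6 by hydrolysis and decarboxylation; 6 comes from intramolecular Claisen ring closure of keto diester 5.
- 5 comes from the key intermolecular Michael addition of aryloxymalonate 3 to methyl vinyl ketone 4; 3 comes from 2,4-dibromophenol 1 and chloromalonate 2.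
- Ring order: the 2,4-dibromophenyl ring is bought intact; the second six-membered ring is closed in step 3 and aromatised last.

Assumption: the target has no stereocentre (it is achiral), so no enantiocontrol is needed; the sp3 intermediates 6–10 are racemic and their stereocentres vanish on aromatisation.

**Route**

Step 1
Reactants: 1 2,4-dibromophenol; 2 dimethyl 2-chloromalonate
Product: 3 dimethyl 2-(2,4-dibromophenoxy)malonate
Conditions: K2CO3 (1.5 equiv), acetone, reflux
Reagents that add atoms: none
Why: Williamson-type SN2 O-alkylation of the acidic phenol by the doubly activated chloride is the standard entry to aryloxymalonates and creates no stereocentre.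

Step 2
Reactants: 3 dimethyl 2-(2,4-dibromophenoxy)malonate; 4 methyl vinyl ketone
Product: 5 dimethyl 2-(2,4-dibromophenoxy)-2-(3-oxobutyl)malonate
Conditions: MVK (1.2 equiv), DBU (10 mol %), MeCN, 0 °C to rt
Reagents that add atoms: none
Why: Base-catalysed intermolecular Michael addition of the soft malonate carbanion to the unhindered enone forms the C–C bond that becomes C5–C6 of the phenol ring, and the new quaternary carbon carries two identical esters, so it is not a stereocentre.

Step 3
Reactants: 5 dimethyl 2-(2,4-dibromophenoxy)-2-(3-oxobutyl)malonate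
Product: 6 rac-methyl 1-(2,4-dibromophenoxy)-2,4-dioxocyclohexane-1-carboxylate
Conditions: NaOMe (1.5 equiv), MeOH, reflux; then aq. HCl to pH 2
Reagents that add atoms: none
Why: Intramolecular Claisen (Dieckmann-type) acylation of the methyl ketone enolate by one of the two enantiotopic esters closes the six-membered ring as in the dimedone synthesis, driven by the stabilised β-diketone enolate, and gives the quaternary centre as a racemate that is erased later.

Step 4
Reactants: 6 rac-methyl 1-(2,4-dibromophenoxy)-2,4-dioxocyclohexane-1-carboxylate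
Product: 8 rac-4-(2,4-dibromophenoxy)cyclohexane-1,3-dione, via β-keto acid 7 (not isolated)
Conditions: 6 M aq. HCl, AcOH, 100 °C
Reagents that add atoms: none
Why: Acid hydrolysis of the methyl ester gives a β-keto acid that decarboxylates through the usual six-membered transition state, while the diaryl ether and aryl bromides are inert to acid; C4 is racemic and unimportant.

Step 5
Reactants: 8 rac-4-(2,4-dibromophenoxy)cyclohexane-1,3-dione
Product: 9 rac-2-bromo-4-(2,4-dibromophenoxy)cyclohexane-1,3-dione
Conditions: NBS (1.0 equiv), CH2Cl2, 0 °C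
Reagents that add atoms: N-bromosuccinimide O=C1CCC(=O)N1Br
Why: Electrophilic α-bromination of the fully enolised 1,3-dione occurs at C2, which is far more nucleophilic than the deactivated dibromophenyl ether ring or C4.

Step 6
Reactants: 9 rac-2-bromo-4-(2,4-dibromophenoxy)cyclohexane-1,3-dione
Product: 10 rac-2,3-dibromo-6-(2,4-dibromophenoxy)cyclohex-2-en-1-one
Conditions: (COBr)2 (1.3 equiv), DMF (cat.), CH2Cl2, 0 °C to rt
Reagents that add atoms: oxalyl bromide O=C(Br)C(=O)Br
Why: Vilsmeier-type activation of the less hindered, less deactivated enol oxygen (the one remote from the C–OAr carbon) followed by addition–elimination of bromide gives the vinylogous acyl bromide with the ketone kept next to the aryloxy carbon.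

Step 7
Reactants: 10 rac-2,3-dibromo-6-(2,4-dibromophenoxy)cyclohex-2-en-1-one
Product: 11 2,3-dibromo-6-(2,4-dibromophenoxy)phenol
Conditions: DDQ (1.5 equiv), anhydrous TsOH (5 mol %), 1,4-dioxane, 100 °C
Reagents that add atoms: none
Why: DDQ dehydrogenation (acid-promoted enolisation, hydride abstraction, tautomerisation of the dienone) is driven by aromatisation and uses no electrophilic bromine, so the open position para to the new OH is not brominated.

**Compound list**
1 | 2,4-dibromophenol | Oc1ccc(Br)cc1Br | starting material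
2 | dimethyl 2-chloromalonate | COC(=O)C(Cl)C(=O)OC | starting material
3 | dimethyl 2-(2,4-dibromophenoxy)malonate | COC(=O)C(Oc1ccc(Br)cc1Br)C(=O)OC | intermediate
4 | methyl vinyl ketone (but-3-en-2-one) | CC(=O)C=C | starting material
5 | dimethyl 2-(2,4-dibromophenoxy)-2-(3-oxobutyl)malonate | COC(=O)C(CCC(C)=O)(Oc1ccc(Br)cc1Br)C(=O)OC | intermediate
6 | rac-methyl 1-(2,4-dibromophenoxy)-2,4-dioxocyclohexane-1-carboxylate (largely enolised) | COC(=O)C1(Oc2ccc(Br)cc2Br)CCC(=O)CC1=O | intermediate
7 | rac-1-(2,4-dibromophenoxy)-2,4-dioxocyclohexane-1-carboxylic acid (β-keto acid, not isolated) | OC(=O)C1(Oc2ccc(Br)cc2Br)CCC(=O)CC1=O | intermediate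
8 | rac-4-(2,4-dibromophenoxy)cyclohexane-1,3-dione (largely enolised) | O=C1CCC(Oc2ccc(Br)cc2Br)C(=O)C1 | intermediate
9 | rac-2-bromo-4-(2,4-dibromophenoxy)cyclohexane-1,3-dione (enolised, drawn as diketone) | O=C1CCC(Oc2ccc(Br)cc2Br)C(=O)C1Br | intermediate
10 | rac-2,3-dibromo-6-(2,4-dibromophenoxy)cyclohex-2-en-1-one | O=C1C(Br)=C(Br)CCC1Oc1ccc(Br)cc1Br | intermediate
11 | 2,3-dibromo-6-(2,4-dibromophenoxy)phenol | Oc1c(Oc2ccc(Br)cc2Br)ccc(Br)c1Br | target

**Step count and risks**
Total step count: 7. Longest linear sequence: 7 steps (1 to 11).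

Steps most likely to fail:

Step 3 (Claisen ring closure onto an ester at a fully substituted aryloxy carbon; retro-Michael loss of MVK can compete). The fallback sets out from 1 and returns at 8. Compound 1 is O-alkylated with chloroacetone (K2CO3, acetone) to 1-(2,4-dibromophenoxy)propan-2-one F1. Its thermodynamic enolate at the aryloxy-bearing carbon (NaH, toluene, −10 °C to rt) adds to methyl acrylate in a Michael reaction to give methyl 4-(2,4-dibromophenoxy)-5-oxohexanoate F2. F2 closes in the same pot by Claisen condensation of its methyl ketone enolate onto the ester and gives 8 directly, with no quaternary ester and no decarboxylation.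

Step 6 (regiochemistry of the vinyl bromide; the wrong enol oxygen could be activated). The fallback sets out from 6 and returns at 10. In 6 the quaternary C1 shields the C2 carbonyl, so the functionalisation is done before decarboxylation. NBS gives methyl 3-bromo-1-(2,4-dibromophenoxy)-2,4-dioxocyclohexane-1-carboxylate F3. Oxalyl bromide with catalytic DMF then converts only the remote enol oxygen, giving methyl 3,4-dibromo-1-(2,4-dibromophenoxy)-2-oxocyclohex-3-ene-1-carboxylate F4. Dealkoxycarbonylation of F4 with LiBr in wet DMF at 110 °C delivers 10; bromide is the nucleophile, so any vinylic halide exchange is degenerate.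

Step 7 (DDQ dehydrogenation of an electron-poor dibromoenone may be sluggish). The fallback sets out from 10 and returns at 11. α'-Deprotonation of 10 with LiHMDS (THF, −78 °C) and trapping with PhSeCl gives 2,3-dibromo-6-(2,4-dibromophenoxy)-6-(phenylselanyl)cyclohex-2-en-1-one F5. H2O2 with pyridine (CH2Cl2, 0 °C to rt) oxidises F5 to 2,3-dibromo-6-(2,4-dibromophenoxy)-6-(phenylseleninyl)cyclohex-2-en-1-one F6. F6 undergoes syn-elimination to 2,3-dibromo-6-(2,4-dibromophenoxy)cyclohexa-2,5-dien-1-one F7, which tautomerises spontaneously to 11.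

Further compounds
F1 | step 3 | 1-(2,4-dibromophenoxy)propan-2-one | CC(=O)COc1ccc(Br)cc1Br
F2 | step 3 | methyl 4-(2,4-dibromophenoxy)-5-oxohexanoate | COC(=O)CCC(Oc1ccc(Br)cc1Br)C(C)=O
F3 | step 6 | methyl 3-bromo-1-(2,4-dibromophenoxy)-2,4-dioxocyclohexane-1-carboxylate | COC(=O)C1(Oc2ccc(Br)cc2Br)CCC(=O)C(Br)C1=O
F4 | step 6 | methyl 3,4-dibromo-1-(2,4-dibromophenoxy)-2-oxocyclohex-3-ene-1-carboxylate | COC(=O)C1(Oc2ccc(Br)cc2Br)CCC(Br)=C(Br)C1=O
F5 | step 7 | 2,3-dibromo-6-(2,4-dibromophenoxy)-6-(phenylselanyl)cyclohex-2-en-1-one | O=C1C(Br)=C(Br)CCC1([Se]c1ccccc1)Oc1ccc(Br)cc1Br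
F6 | step 7 | 2,3-dibromo-6-(2,4-dibromophenoxy)-6-(phenylseleninyl)cyclohex-2-en-1-one | O=C1C(Br)=C(Br)CCC1([Se](=O)c1ccccc1)Oc1ccc(Br)cc1Br
F7 | step 7 | 2,3-dibromo-6-(2,4-dibromophenoxy)cyclohexa-2,5-dien-1-one | O=C1C(Br)=C(Br)CC=C1Oc1ccc(Br)cc1Br
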